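- We decide to rank these flasks by how early the back reaction catches the forward one, and to carry a single number for that from the oak run.

| setting | oak | beta | delta | epsilon | alpha | gamma | theta |
|---|---|---|---|---|---|---|---|
| substrate | 0.32 M | 0.80 M | 1.5 M | 0.25 M | 2.0 M | 1.0 M | 0.50 M |
| remark | run made earlier |  |  |  |  |  |  |
| time |  | 6.0 h | 6.0 h | 6.0 h | 6.0 h | 6.0 h | 6.0 h |

oak run (percent of the substrate charged)

| time / h | target / % |
|---|---|
| 0.417 | 13 |
| 1.33 | 26 |
| 2.00 | 35 |
| 3.00 | 44 |
| 5.00 | 53 |
| 6.00 | 55 |

(each reading ± 1.5 percentage points)



* ranking by amount of target, in percent of the substrate charged, from high to low, at 6.0 h (beta / delta / epsilon / alpha / gamma / theta)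
* the amount of target, in percent of the substrate charged of the flask you put first, at 6.0 h
* the amount of target, in percent of the substrate charged of the flask you put last, at 6.0 h

- Fastest rung, the start of oak: by the first reading oak has gained 0.312 h⁻¹ as a fraction of its charge, so we take this as a forward constant k, first order in substrate, with a time 1/k of 3.21 h.
- Next rung, the end of oak: the last two readings give a gain of 0.0200 h⁻¹, a reading with its scatter. That is less than the 0.140 h⁻¹ that k would give if the whole part not yet target were still substrate. We suppose that a back flow is one cause of this gap, but these readings do not show how much of the gap it makes up.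
- Slowest rung, the stall: we suppose that substrate gives target plus an equal amount of by-product, and that the two recombine. With y the fraction of the charge present as target, oak gives 0.215 M at 6.00 h. We carry this as the stall quotient Q, the charge c times y squared over the part of the charge not target (the reaction quotient). At 3.00 h oak's quotient was 0.111 M, so it is still climbing.
- Our reckoning: holding Q, alpha, richer than epsilon, stops lower, at 27.9% against 59.2% for epsilon. Since Q is still climbing, we take alpha's figure as a floor.
- The forecast gives epsilon > theta > beta > gamma > delta > alpha, with 60% on top and 26% at the bottom. Its ground: “dilute flasks should rank highest”.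
- The flasks give epsilon > theta > beta > gamma > delta > alpha, with 58.3% on top and 35.2% at the bottom, 9.2 percentage points above the forecast.

    target ⇌ isomer of the product (K = 8.80, k = 0.00950 h⁻¹)
    substrate ⇌ dormant form (K = 0.520, k = 0.0950 h⁻¹)
    substrate ⇌ target + by-product (K = 0.580 M, k = 0.260 h⁻¹)

- Alpha's quotient at 6.00 h is 0.383 M, above oak's 0.215 M. We carry it to the neighbour flask, alpha with 1.2 M of substrate: it gives 42.7% of target, where oak's quotient gives 34.3%. That neighbour flask holds 41.9% of target at 6.00 h, with 39.1% of its charge still substrate.

Readings and results stem from a simulated flask with constants of no real substance; the scatter is artificial.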